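**Plan**

1. Retrosynthetic cuts, in order: the aryl ester bond between butanoyl C1 and the phenol oxygen; the acetyl C–O bond on the C3 oxygen; the C3–O bond, traced back to a C3–B bond; and, in the aromatic half, the bond between the ring carbon ortho to the phenol oxygen and the prenyl CH2.
2. Enabling feature: the only stereocentre, C3 of the butanoyl chain, carries oxygen and lies β to the acyl carbon C1. This is the pattern left by adding a boryl nucleophile to C3 of an (E)-but-2-enoate and oxidising C–B to C–O. The only ring, the benzene ring, is bought intact and no ring is formed.
3. Forward order: tert-butyl crotonate 1 and diboron 2 give boronate 3, then alcohol 4, acetate 5 and acid 6. Separately, methyl 4-hydroxycinnamate 7 is C-prenylated with prenyl bromide 8 (through phenoxide 9) to phenol 10. Acid 6 and phenol 10 are joined (through O-acylisourea 11) to the target 12.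
4. Stereochemistry: (S) at C3 is set by the chiral ferrocenyl diphosphine on copper in step 1 and carried through the stereoretentive boron-to-oxygen oxidation. The (E)-cinnamate geometry is bought with 7. No later step touches either element.
5. Ordering logic: borylation and tert-butyl ester acidolysis are done on the small fragment, because the cinnamate would accept the copper boryl and the ortho-prenyl phenol would not tolerate trifluoroacetic acid.

Key step: step 1

Assumption: (S)-1-[(Rp)-2-(diphenylphosphino)ferrocenyl]ethyldicyclohexylphosphine is taken to deliver boron to the face of 1 that gives (S)-3; the sense is to be checked on alcohol 4 against the known (S)-(+)-alcohol, and the mirror-image ligand, equally available, is used if it proves opposite.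

**Route**

Step 1
Reactants: 1 tert-butyl (E)-but-2-enoate (tert-butyl crotonate); 2 bis(pinacolato)diboron
Product: 3 tert-butyl (S)-3-(4,4,5,5-tetramethyl-1,3,2-dioxaborolan-2-yl)butanoate
Conditions: CuCl (3 mol %), NaOtBu (6 mol %), (S)-1-[(Rp)-2-(diphenylphosphino)ferrocenyl]ethyldicyclohexylphosphine (4 mol %), MeOH (2 equiv), THF, rt
Reagents that add atoms: none
Why: CuCl and NaOtBu give a ligated copper tert-butoxide that undergoes σ-bond metathesis with 2 to a boryl complex of monovalent copper; this adds syn across C2=C3 of 1 with boron going to the β-carbon C3, and methanol protonates the resulting copper enolate at C2, releasing 3 and a copper methoxide that re-enters the cycle with 2. The closest known reaction type is the copper-catalysed enantioselective β-borylation (conjugate boryl addition) of α,β-unsaturated esters with chiral diphosphines and an alcohol additive. No ring is closed; the step forms the C3–B bond and the C2–H bond. The new stereocentre C3 is controlled by the catalyst: the planar- and centrally chiral ferrocenyl diphosphine leaves one enantioface of the copper-bound alkene open to boryl migration. The step needs β-regioselectivity and enantioface selectivity on an acceptor whose β-substituents differ only as methyl versus hydrogen; the polarisation of the enoate secures the first, and the single (E) geometry of 1 together with the bulky tert-butyl ester, which fixes how the substrate sits in the chiral pocket and resists transesterification by methoxide, secures the second. It is run on the bare crotonate because the cinnamate of the target would compete for the copper boryl.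

Step 2
Reactants: 3 tert-butyl (S)-3-(4,4,5,5-tetramethyl-1,3,2-dioxaborolan-2-yl)butanoate
Product: 4 tert-butyl (S)-3-hydroxybutanoate
Conditions: NaBO3·4H2O (4 equiv), THF/H2O (1:1), rt
Reagents that add atoms: sodium perborate tetrahydrate, NaBO3·4H2O, SMILES [Na+].[Na+].O[B-]1(O)OO[B-](O)(O)OO1.O.O.O.O.O.O
Why: Oxidation of a secondary alkylboronate by peroxide proceeds by addition of the peroxo oxygen to boron and 1,2-migration of C3 from boron to oxygen with retention, so (S)-3 should give (S)-4, and the mildly basic perborate leaves the tert-butyl ester intact.

Step 3
Reactants: 4 tert-butyl (S)-3-hydroxybutanoate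
Product: 5 tert-butyl (S)-3-acetoxybutanoate
Conditions: Ac2O (1.5 equiv), pyridine (2 equiv), DMAP (5 mol %), CH2Cl2, 0 °C to rt
Reagents that add atoms: acetic anhydride, SMILES CC(=O)OC(C)=O
Why: DMAP-catalysed O-acetylation of a secondary alcohol leaves the C3–O bond untouched, so the configuration is kept, and the hindered, weakly acidifying tert-butyl ester makes base-induced β-elimination slow under amine bases.

Step 4
Reactants: 5 tert-butyl (S)-3-acetoxybutanoate
Product: 6 (S)-3-acetoxybutanoic acid
Conditions: TFA/CH2Cl2 (1:3), 0 °C to rt; co-evaporation with toluene
Reagents that add atoms: none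
Why: Acidolysis of a tert-butyl ester proceeds through the tert-butyl cation with loss of 2-methylpropene, conditions under which the secondary acetate and the non-ionisable C3 stereocentre are inert.

Step 5
Reactants: 7 methyl (E)-3-(4-hydroxyphenyl)prop-2-enoate (methyl 4-hydroxycinnamate); 8 1-bromo-3-methylbut-2-ene (prenyl bromide)
Product: 10 methyl (E)-3-[4-hydroxy-3-(3-methylbut-2-en-1-yl)phenyl]prop-2-enoate, via sodium 4-[(E)-3-methoxy-3-oxoprop-1-en-1-yl]phenolate 9 (not isolated)
Conditions: NaH (1.1 equiv), toluene, 0 °C to rt; then 8 (1.0 equiv), rt, dark
Reagents that add atoms: none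
Why: In a non-polar solvent the aggregated sodium phenoxide keeps its oxygen tied to the cation, so SN2 attack on the primary carbon of the allylic bromide comes from the ortho ring carbon (ortho C-allylation of a phenoxide ion pair); the para position is blocked, the two ortho positions are equivalent, and limiting the bromide to one equivalent restrains a second prenylation.

Step 6
Reactants: 6 (S)-3-acetoxybutanoic acid; 10 methyl (E)-3-[4-hydroxy-3-(3-methylbut-2-en-1-yl)phenyl]prop-2-enoate
Product: 12 methyl (E)-3-[4-{[(S)-3-acetoxybutanoyl]oxy}-3-(3-methylbut-2-en-1-yl)phenyl]prop-2-enoate, via N,N'-dicyclohexyl-O-[(S)-3-acetoxybutanoyl]isourea 11 (not isolated)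
Conditions: N,N'-dicyclohexylcarbodiimide (1.1 equiv), DMAP (10 mol %), CH2Cl2, 0 °C to rt
Reagents that add atoms: none
Why: Steglich esterification, in which the carbodiimide activates the acid and DMAP passes the acyl group to the phenol, is neutral and acid-free, so the prenyl alkene, the cinnamate and the methyl ester are spared, and C3, being β to the carbonyl, cannot epimerise by enolisation.

**Compound list**

1 | tert-butyl (E)-but-2-enoate | C/C=C/C(=O)OC(C)(C)C | starting material
2 | bis(pinacolato)diboron | CC1(C)OB(OC1(C)C)B1OC(C)(C)C(C)(C)O1 | starting material
3 | tert-butyl (S)-3-(4,4,5,5-tetramethyl-1,3,2-dioxaborolan-2-yl)butanoate | CC(C)(C)OC(=O)C[C@H](C)B1OC(C)(C)C(C)(C)O1 | intermediate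
4 | tert-butyl (S)-3-hydroxybutanoate | CC(C)(C)OC(=O)C[C@H](C)O | intermediate
5 | tert-butyl (S)-3-acetoxybutanoate | CC(C)(C)OC(=O)C[C@H](C)OC(C)=O | intermediate
6 | (S)-3-acetoxybutanoic acid | OC(=O)C[C@H](C)OC(C)=O | intermediate
7 | methyl (E)-3-(4-hydroxyphenyl)prop-2-enoate | COC(=O)/C=C/c1ccc(O)cc1 | starting material
8 | 1-bromo-3-methylbut-2-ene (prenyl bromide) | CC(C)=CCBr | starting material
9 | sodium 4-[(E)-3-methoxy-3-oxoprop-1-en-1-yl]phenolate | COC(=O)/C=C/c1ccc([O-])cc1.[Na+] | intermediate (not isolated)
10 | methyl (E)-3-[4-hydroxy-3-(3-methylbut-2-en-1-yl)phenyl]prop-2-enoate | COC(=O)/C=C/c1ccc(O)c(CC=C(C)C)c1 | intermediate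
11 | N,N'-dicyclohexyl-O-[(S)-3-acetoxybutanoyl]isourea (one tautomer drawn) | C1CCC(CC1)NC(=NC1CCCCC1)OC(=O)C[C@H](C)OC(C)=O | intermediate (not isolated)
12 | methyl (E)-3-[4-{[(S)-3-acetoxybutanoyl]oxy}-3-(3-methylbut-2-en-1-yl)phenyl]prop-2-enoate (CNP0290147.1) | COC(=O)/C=C/c1ccc(OC(=O)C[C@H](C)OC(C)=O)c(CC=C(C)C)c1 | target

**Step count**

Total steps: 6. Longest linear sequence: 5 (steps 1, 2, 3, 4 and 6); step 5 runs in parallel.

**Steps most likely to fail**

Step 5. Competing O-alkylation, a second prenylation at the other ortho carbon and sluggish reaction of the acceptor-substituted, poorly soluble phenoxide could leave little mono-C-prenylated material. The fallback avoids phenoxide C-alkylation altogether. It sets out from 7. O-Allylation with allyl bromide and K2CO3 in refluxing acetone should give methyl (E)-3-[4-(prop-2-en-1-yloxy)phenyl]prop-2-enoate F1. Aromatic Claisen rearrangement in N,N-diethylaniline at about 200 °C should move the allyl group to the only open ortho position and give methyl (E)-3-[4-hydroxy-3-(prop-2-en-1-yl)phenyl]prop-2-enoate F2. Cross-metathesis of the terminal alkene with excess 2-methylbut-2-ene and the second-generation Grubbs catalyst (H2IMes)(PCy3)Cl2Ru=CHPh in CH2Cl2 at 40 °C should then turn allyl into prenyl. The electron-poor, 1,2-disubstituted cinnamate alkene is expected to stay out of the metathesis. The sequence returns to the route at 10.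

Step 1. Enantioface discrimination may be incomplete, since the catalyst must tell methyl from hydrogen at C3 and any ligand-free copper boryl adds without selectivity. The fallback adds a second, independent stereochemical filter after the oxidation. It sets out from 4 of insufficient enantiomeric purity. Immobilised Candida antarctica lipase B with vinyl acetate in tert-butyl methyl ether at rt is expected to acetylate the minor (R)-alcohol selectively, to tert-butyl (R)-3-acetoxybutanoate F3. This is separated by chromatography or distillation from the unreacted (S)-alcohol, which returns to the route at 4.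

Step 6. Deprotonation at C2 of the activated acyl species by DMAP, with loss of acetate (β-elimination to a crotonyl derivative), and O-to-N acyl migration to an N-acylurea when the ortho-substituted phenol attacks slowly, could both divert the acid. The fallback replaces in-flask carbodiimide activation by a preformed acyl halide and needs no nucleophilic catalyst. It sets out from 6. Oxalyl chloride with catalytic DMF in CH2Cl2 at 0 °C should give (S)-3-acetoxybutanoyl chloride F4, which is freed of volatiles and added to 10 and pyridine in CH2Cl2 at −20 °C. The HCl is trapped as the pyridinium salt, so the prenyl group is not exposed to acid, and the sequence returns to the route at 12.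

**Further compounds**

F1 | step 5 | methyl (E)-3-[4-(prop-2-en-1-yloxy)phenyl]prop-2-enoate | COC(=O)/C=C/c1ccc(OCC=C)cc1
F2 | step 5 | methyl (E)-3-[4-hydroxy-3-(prop-2-en-1-yl)phenyl]prop-2-enoate | COC(=O)/C=C/c1ccc(O)c(CC=C)c1
F3 | step 1 | tert-butyl (R)-3-acetoxybutanoate | CC(C)(C)OC(=O)C[C@@H](C)OC(C)=O
F4 | step 6 | (S)-3-acetoxybutanoyl chloride | ClC(=O)C[C@H](C)OC(C)=O
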